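The 4 questions below ask about one amount: the Z standing in each flask at the end.

all flasks: L 0.039 M; E 0.74 mM; time 4.0 d
- winter: temperature 55 °C
- summer: temperature 25 °C
- dusk: temperature 40 °C

    D + E → X + Z (k1 = 19.0 L mol⁻¹ h⁻¹, Ea1 = 69.0 kJ mol⁻¹)
    D + X → Z + X, rate k2*[X]*[D] (k2 = 25.5 L mol⁻¹ h⁻¹, Ea2 = 48.0 kJ mol⁻¹)
    L ⇌ D, rate k3*(cs3 - [D]) while solid is left; crystals form when [D] > cs3 (cs3 = 17 mM, k3 = 0.0248 h⁻¹)
    (constants at 25 °C)

- given per volume of solution although it is solid: L
- at 25 °C the constants are as listed, elsewhere as the activation energies make them
- at the start none of L is in solution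

* the flask with the highest amount of Z, in percent of the L charged ("all alike" if they lie within 1.5 percentage points) (winter / summer / dusk / all alike)
* final Z, as a percentage of the L charged, in winter
* final Z, as a percentage of the L charged, in summer
* final Z, as a percentage of the L charged, in dusk

L starts as solid, so D appears only by dissolving. With coefficient κ and solubility s, that feed is κs = 0.422 mM h⁻¹ at zero D, and it has no activation energy, so warming leaves it alone. But D builds up and slows its own feed.

Each E gives one X and no step removes X, so we take X at 0.74 mM from the start. Step 1 itself can put 1.90 % of the L charged into Z, and we set that aside. D is then consumed with the pseudo-first-order constant p, which is the temperature's value of the propagation constant times X.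

In winter, propagation is 5.9 times its summer speed, so p = 0.111 h⁻¹. This gives 3.11 mM for the holding level H = κs/(κ + p), the D at which dissolving matches propagation. That is 7.97 % of the L charged.

D approaches H with time constant τ = 1/(κ + p), here 7.37 h, and Z then grows as pH(t − τ). Winter reaches 30.5 mM, or 78.3 %. With D added, we reckon 86.3 % dissolved, less than the charge, so we expect solid to remain in winter.

Summer has p = 0.0189 h⁻¹, H = 9.65 mM and Z = 13.3 mM, or 34.1 %. For dusk we roughly take the root of the winter factor: p = 0.0457 h⁻¹, H = 5.98 mM, and Z reaches 22.4 mM, or 57.3 %.

The forecast says 78.5 % in winter, 59 % at dusk and 34 % in summer, with winter highest, on the grounds that “Warming speeds propagation, which holds D lower”. Our dusk figure lies below its number.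

The flasks end at 78.4 % in winter, 58.5 % at dusk and 33.9 % in summer, so winter is highest. At dusk, at 4.00 d, D is made 1.00 times as fast as it is used up, net, and it stands at 14.9 % of the L charged against an H of 15.3 %. In winter, at 4.00 d, D reads 7.97 % against 7.97 %. A dusk flask with 1.8 × 10⁻⁴ M of E has p = 0.0111 h⁻¹, so H is 30.1 %; it reads D 28.8 % and Z 23.9 %.

All constants stand for no real mixture; no experiment stands behind them.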